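## Analysis of the target

Labdane numbering is used throughout: ring A is C1–C5 and C10, ring B is C5–C10, the side chain is C11–C15 with C16 on C13, C17 is the methylene carbon, C18 is the equatorial and C19 the axial carbon on C4, and C20 is the methyl on C10.

- Target 34 is a trans-fused decalin with an exocyclic C8=C17 methylene, a C9 side chain ending in the C15 carboxylic acid, and an (E)-p-coumarate on the equatorial C18 methylene.
- It has five stereocentres, (4S,5S,9R,10S,13S). Four are contiguous on the decalin: the C10 and C4 methyls are syn-diaxial, H5 and H9 lie on the opposite face, and the C9 chain is equatorial.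
- C13 sits four bonds from the ring and cannot be controlled from it, so it needs reagent control.
- C4 and C10 are both quaternary and flank C5. The two one-carbon groups on C4 differ only in oxidation level.
- The methylene rules out hydrogenation and strong acid, and it moves into conjugation as soon as a carbonyl group sits at C6 or C11 under equilibrating conditions.
- The cinnamate is cleaved by hydride and hydroxide, and both the phenol and the acid must be unmasked at the end without touching it.
- The strategy rests on ring B: C8 carries the methylene, C9 carries C11 and is bonded to the quaternary C10. This is the pattern left when a diene C10=C5–C6=C7 adds across only the 2,3-double bond of a buta-2,3-dienoate.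

## Retrosynthetic reasoning

**Unmasking.** 34 is traced to 33, in which the phenol is a silyl ether and the C15 acid a 2-(trimethylsilyl)ethyl ester. Both O–protecting-group bonds fall to fluoride in one operation, which spares the cinnamate ester and the methylene.

**C19 methyl and the coumarate.** The C19 methyl of 33 is traced to the aldehyde 31 through its tosylhydrazone 32, and 31 to the alcohol 30. The C18–O acyl bond of 30 is then cut to give diol 26 and the protected acid 29, which comes from p-coumaric acid 27 through 28. The cut is made here because the two hydroxymethyl groups of 26 differ only through the rigid trans-decalin: the axial one is screened by the syn-axial C10 methyl. Acylating the equatorial one with the final acyl group avoids a protect–deprotect pair, and the forward reaction has to make C4 a stereocentre by that discrimination.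

**Side chain.** Diol 26 comes from acetonide 25. The C13–H bond of 25 is traced to enoate 24, the C13=C14 bond of 24 to ketone 20 and phosphonate 23 (from 21 and 22), and the C11=C12 bond of enone 19 to aldehyde 18, which comes from ester 16 through alcohol 17. Each alkene is conjugated when it is reduced, so copper hydride can saturate it and leave the isolated methylene alone. The forward sequence must set C13 by ligand control.

**C6 oxygen.** Ester 16 is traced through xanthate 15 and alcohol 14 to ketone 13 and the silyl enol ether 12. The C6 oxygen is a relic of the diene. The forward sequence must set C5 by protonation of the enol ether and then remove the oxygen without letting the methylene conjugate with the C6 carbonyl.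

**Ring B (key disconnection).** The C7–C8 and C9–C10 bonds of 12 are cut to give diene 10 and ethyl buta-2,3-dienoate 11. No other cut delivers the methylene, the C9 carbon substituent and the C10 quaternary centre at once from two simple fragments. The spiro-acetonide keeps 10 achiral, so one catalyst-controlled event has to fix the absolute configuration at C10 and the relative configuration at C9.

**Diene.** Diene 10 is the silyl enol ether of ketone 9. Its C5–C6 bond is cut at the enol triflate 7 (coupling via 8), and 7 comes from ketone 6, which has a single enolisable position. Ketone 6 is traced through 5, 4, 3 and 2 to ethyl 2-oxocyclohexane-1-carboxylate 1, whose ester carbon and a one-carbon aldol provide the two C4 arms.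

## Alternatives that were turned down

**Alternative 1:** trienal Diels–Alder.
- Disconnection: C3–C4 and C5–C10, unfolding both rings of aldehyde A1 into the acyclic trienal A2.
- Forward key step: intramolecular Diels–Alder of A2, the (E)-2-methyl-2-enal C4=C5 adding to the diene C10=C1–C2=C3, to give A1.
- For: C4, C5 and C10 are set at once and both rings are formed. C4 is differentiated from the start (CHO against CH3), so no desymmetrisation and no C6 oxygen are needed. On C4 it is stronger than the chosen plan.
- Against: A2 is a long chain with two defined trisubstituted alkenes and two preset stereocentres (C9, C13). The cycloaddition joins a trisubstituted dienophile to a fully substituted diene terminus whose methyl is inside, so two quaternary carbons form in one hindered step. Facial control rests on C9 alone. Afterwards C1=C2 must be hydrogenated, the C8 ketal removed, and C8 methylenated next to the epimerisable C9.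
- Comparison: the chosen plan gives up the built-in C4 differentiation. In return it has a short achiral precursor, catalytic absolute control, and a methylene that is formed in the cycloaddition and not by late olefination.

**Alternative 2:** dehydroabietic acid ring A with C4 and C10 exchanged.
- Disconnection: C8–C9, opening ring B of A3 to the ynal A4. A4 is derived from dehydroabietic acid A5, whose carboxyl-bearing carbon becomes C10 and whose aryl-bearing carbon becomes C4.
- Forward key step: reductive aldehyde–alkyne cyclisation of A4 with a zerovalent nickel phosphine catalyst and a trialkylsilane, giving the allylic silyl ether A3 with an exocyclic C9=C11 alkene.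
- For: the ring closure is of a well-precedented type, stronger on precedent than the chosen key step. C4, C5 and C10 come from the chiral pool, so no enantioselective step and no desymmetrisation are needed for the decalin.
- Against: the aromatic ring and isopropyl group of A5 must be degraded to one carbon on C4 and a three-carbon aldehyde chain on C5, with three carbonyl-level carbons kept apart, two of them neopentyl. The alkyne must be built on the neopentyl C10 and joined to a chiral C12–C15 unit. After the cyclisation C9 is still sp2, so C9=C11 must be reduced with control and C8–O oxidised and methylenated beside C9.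
- Comparison: far more steps than the chosen plan, which sets C9 and the methylene in the bond-forming event itself and is convergent.

**Alternative 3:** intramolecular silyloxydiene–enoate Diels–Alder.
- Disconnection: C5–C10 and C8–C9 of A6, unfolding to the triene A7.
- Forward key step: with a dialkylaluminium chloride or heat, the (E)-3-methyl-2-enoate C9=C10 of A7 adds to the (E,E)-1-silyloxydiene C5=C6–C7=C8. This closes ring B and, through the C1–C4 tether, ring A.
- For: it is intramolecular and sets C5, C9 and C10 together. The cis relation of the C9 ester and C10 methyl follows from the enoate geometry. C4 is already differentiated and there is no C6 oxygen. On these points it is stronger.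
- Against: A7 needs the quaternary C4 made enantioselectively in an open chain. Its two small substituents (CH3 and CH2OSi) differ little in size, so C4 gives weak facial control over C5 and C10. The C8 oxygen must later become the methylene through a C8 ketone β to the C9 ester (an enolised β-keto ester that resists olefination), and C6=C7 must be hydrogenated first.
- Comparison: the chosen plan pays with a C6 deoxygenation and a late C4 desymmetrisation, but it uses an achiral precursor, takes its absolute configuration from a catalyst, and forms the methylene directly.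

Key step: step 9

## Route

Assumption: the hand of the two chiral catalysts (steps 9 and 19) is assigned by analogy with their usual facial models for acrylate-type esters and (E)-3-methyl-2-enoates; both antipodes of each ligand are commercial, so the mirror-image catalyst is taken if the sense proves opposite.

Step 1
Reactants: 1 ethyl 2-oxocyclohexane-1-carboxylate
Product: 2 ethyl 1-(hydroxymethyl)-2-oxocyclohexane-1-carboxylate (racemic)
Conditions: aq. CH2O (37%), KHCO3 (cat.), THF, rt
Reagents that add atoms: formaldehyde, C=O
Why: Aldol addition of the doubly activated α-carbon of the β-keto ester to formaldehyde under catalytic base; the quaternary product cannot dehydrate.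

Step 2
Reactants: 2 ethyl 1-(hydroxymethyl)-2-oxocyclohexane-1-carboxylate
Product: 3 2,2-bis(hydroxymethyl)cyclohexan-1-ol (racemic)
Conditions: LiAlH4, THF, −40 °C → rt
Reagents that add atoms: none
Why: Hydride reduction of ketone and ester together; at low temperature reduction should outpace retro-aldol loss of formaldehyde from the aluminium alkoxide. The carbinol centre is racemic and is removed in step 4.

Step 3
Reactants: 3 2,2-bis(hydroxymethyl)cyclohexan-1-ol
Product: 4 3,3-dimethyl-2,4-dioxaspiro[5.5]undecan-7-ol (racemic)
Conditions: 2-methoxypropene, PPTS (cat.), DMF, 0 °C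
Reagents that add atoms: 2-methoxypropene, C=C(C)OC
Why: Kinetic acetonide formation: a primary hydroxyl captures the enol ether and the mixed ketal closes onto the second primary hydroxyl to give the 5,5-disubstituted 1,3-dioxane. Any ring-fused isomer would appear as an aldehyde after step 4 and is removed there.

Step 4
Reactants: 4 3,3-dimethyl-2,4-dioxaspiro[5.5]undecan-7-ol
Product: 5 3,3-dimethyl-2,4-dioxaspiro[5.5]undecan-7-one
Conditions: DMP (triacetoxyperiodinane), NaHCO3, CH2Cl2, rt
Reagents that add atoms: none
Why: Dess–Martin oxidation of the secondary alcohol under buffered conditions that spare the acetonide; the ketone has a single enolisable α-position.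

Step 5
Reactants: 5 3,3-dimethyl-2,4-dioxaspiro[5.5]undecan-7-one
Product: 6 3,3,8-trimethyl-2,4-dioxaspiro[5.5]undecan-7-one (racemic)
Conditions: LiN(iPr)2, THF, −78 °C; MeI, −78 → 0 °C
Reagents that add atoms: iodomethane, CI
Why: Enolate alkylation; only one enolate can form because the other α-carbon is quaternary. The new centre (the future C10) is racemic and becomes sp2 in step 6.

Step 6
Reactants: 6 3,3,8-trimethyl-2,4-dioxaspiro[5.5]undecan-7-one
Product: 7 3,3,8-trimethyl-2,4-dioxaspiro[5.5]undec-7-en-7-yl trifluoromethanesulfonate
Conditions: KN(SiMe3)2, THF, −78 °C; PhNTf2, −78 → 0 °C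
Reagents that add atoms: N-phenylbis(trifluoromethanesulfonimide), O=S(=O)(N(c1ccccc1)S(=O)(=O)C(F)(F)F)C(F)(F)F
Why: Removal of the single remaining α-hydrogen and O-sulfonylation of the potassium enolate gives the tetrasubstituted enol triflate regiospecifically.

Step 7
Reactants: 7 3,3,8-trimethyl-2,4-dioxaspiro[5.5]undec-7-en-7-yl trifluoromethanesulfonate
Product: 9 1-(3,3,8-trimethyl-2,4-dioxaspiro[5.5]undec-7-en-7-yl)ethan-1-one, via 2-ethoxydiene 8 (not isolated)
Conditions: tributyl(1-ethoxyvinyl)stannane, Pd(PPh3)4 (5 mol%), LiCl, CuI (cat.), 1,4-dioxane, 90 °C; then aq. oxalic acid, THF, rt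
Reagents that add atoms: tributyl(1-ethoxyvinyl)stannane, CCCC[Sn](CCCC)(CCCC)C(=C)OCC; water, O
Why: Stille coupling of the vinyl triflate (zerovalent palladium, chloride-assisted transmetallation) forms the C5–C6 bond with a masked acetyl group. The 2-ethoxydiene is an enol ether and should hydrolyse much faster than the acetonide under the weak acid.

Step 8
Reactants: 9 1-(3,3,8-trimethyl-2,4-dioxaspiro[5.5]undec-7-en-7-yl)ethan-1-one
Product: 10 tert-butyldimethyl{[1-(3,3,8-trimethyl-2,4-dioxaspiro[5.5]undec-7-en-7-yl)ethenyl]oxy}silane (achiral 2-silyloxydiene C7=C6(OSi)–C5=C10)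
Conditions: TBSOTf, Et3N, CH2Cl2, 0 °C
Reagents that add atoms: tert-butyldimethylsilyl trifluoromethanesulfonate, CC(C)(C)[Si](C)(C)OS(=O)(=O)C(F)(F)F
Why: Soft enolisation removes a proton from the acetyl methyl of the twisted, tetrasubstituted enone and gives the cross-conjugated silyl enol ether. The diene is achiral because the spiro-acetonide is symmetric.

Step 9
Reactants: 10 2-silyloxydiene; 11 ethyl buta-2,3-dienoate
Product: 12 Diels–Alder adduct: ethyl ester with C5=C6 tert-butyldimethylsilyl enol ether, C8 exocyclic methylene, (9R)-ethoxycarbonyl cis to the (10S)-methyl, C4 spiro-acetonide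
Conditions: 11 (1.5 equiv), oxazaborolidinium triflimide from (S)-1-(2-methylphenyl)-3,3-diphenyltetrahydro-1H,3H-pyrrolo[1,2-c][1,3,2]oxazaborole (20 mol%) and HNTf2 (18 mol%), CH2Cl2, −78 → −20 °C
Reagents that add atoms: none
Why: Proposed new method: the boron of the oxazaborolidinium ion binds the ester carbonyl of 11 and activates its 2,3-double bond, and the silyl enol ether terminus C7 of 10 attacks the central allene carbon C8 in a strongly asynchronous [4+2] cycloaddition in which the ester-bearing C9 then closes onto the fully substituted C10; the closest known reactions are Diels–Alder additions of 2-silyloxydienes and of 2,6,6-trisubstituted 1-vinylcyclohexenes to allenic and acetylenic esters, and oxazaborolidinium-catalysed enantioselective Diels–Alder reactions of acrylates. Ring B is closed by intermolecular [4+2] annulation onto ring A through the C7–C8 and C9–C10 bonds; in the stepwise limit this is a 6-endo-trig closure of the boron-bound ester enolate onto the silyloxyallyl cation. C10 is set by the catalyst, which shields one face of the bound allenoate so that only one of the two enantiotopic faces of the achiral diene is attacked. C9 is set relative to C10 by the exo orientation of the complexed ester, expected because the endo position lies under ring A and its C4 spiro-dioxane; this places the ester cis to the C10 methyl, as the target requires. The step needs regioselectivity, which the C6 silyloxy group (nucleophilic C7) and the electrophilic central allene carbon both dictate. It needs chemoselectivity for the 2,3- over the 3,4-double bond, which ester conjugation secures and which leaves C8=C17 as the methylene. It also needs closure at C10 in preference to C6 (cyclobutane), for which the reversibility of a donor–acceptor cyclobutane under the Lewis acid is counted on.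

Step 10
Reactants: 12 Diels–Alder adduct
Product: 14 hydroxy ester: trans-fused decalin, axial C6 hydroxyl cis to the C10 methyl, C8 methylene, C9 ethyl ester, C4 spiro-acetonide, via trans-fused C6 ketone 13 (not isolated)
Conditions: Bu4NF, AcOH, THF, −20 °C; then NaBH4, MeOH, −20 → 0 °C
Reagents that add atoms: none
Why: Fluoride frees the C6 enolate, which acetic acid protonates at C5 from the face opposite the syn-axial C10 methyl and axial C4 arm, giving the trans ring fusion (substrate control, also the thermodynamic outcome). Borohydride reduction in the same flask removes the β,γ-unsaturated ketone before the C8 methylene can move into conjugation. Hydride enters from the open face, so the alcohol is axial; its configuration is immaterial.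

Step 11
Reactants: 14 hydroxy ester
Product: 15 O-(C6) S-methyl dithiocarbonate (xanthate) of 14
Conditions: KN(SiMe3)2, THF, −78 °C; CS2; MeI, −78 °C → rt
Reagents that add atoms: carbon disulfide, S=C=S; iodomethane, CI
Why: Xanthate formation through the potassium alkoxide; CS2 is small enough to reach the hindered axial oxygen. One equivalent of base at −78 °C removes the O–H proton and not the hindered C9–H of the ester.

Step 12
Reactants: 15 xanthate
Product: 16 ethyl ester: trans-decalin with C8 methylene, equatorial C9 ethoxycarbonyl, C4 spiro-acetonide, C6 as CH2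
Conditions: Bu3SnH, AIBN (cat.), toluene, 90 °C
Reagents that add atoms: none
Why: Barton–McCombie deoxygenation; the secondary C6 radical takes hydrogen from the stannane. Its homoallylic relation to C8=C17 is harmless because cyclopropylcarbinyl closure is reversible and rearrangement would lead to a less stable primary radical.

Step 13
Reactants: 16 ethyl ester
Product: 17 C11 primary alcohol (C9 hydroxymethyl, equatorial)
Conditions: LiAlH4, Et2O, 0 °C
Reagents that add atoms: none
Why: Hydride reduction of the ester; the acetonide and the isolated alkene are inert.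

Step 14
Reactants: 17 C11 alcohol
Product: 18 C11 aldehyde
Conditions: DMP, NaHCO3, CH2Cl2, 0 °C
Reagents that add atoms: none
Why: Dess–Martin oxidation under buffered, non-basic conditions should give the aldehyde without epimerising C9 or moving the neighbouring methylene.

Step 15
Reactants: 18 C11 aldehyde
Product: 19 (E)-enone C11=C12–C13(=O)–C16
Conditions: Ph3P=CHC(O)CH3, toluene, 100 °C
Reagents that add atoms: 1-(triphenylphosphoranylidene)propan-2-one, CC(=O)C=P(c1ccccc1)(c1ccccc1)c1ccccc1
Why: Wittig olefination with a stabilised keto ylide, which is too weakly basic to enolise the α-branched aldehyde and gives the (E)-alkene.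

Step 16
Reactants: 19 (E)-enone
Product: 20 saturated methyl ketone (C11–C12 single bond, C13 ketone)
Conditions: [(Ph3P)CuH]6, THF, H2O (degassed), rt
Reagents that add atoms: none
Why: Conjugate reduction by copper hydride saturates only the enone double bond, and water protonates the copper enolate. The isolated C8 methylene is not touched, which a catalytic hydrogenation could not guarantee.

Step 17
Reactants: 21 2-(diethoxyphosphoryl)acetic acid; 22 2-(trimethylsilyl)ethanol
Product: 23 2-(trimethylsilyl)ethyl 2-(diethoxyphosphoryl)acetate
Conditions: DCC, DMAP (cat.), CH2Cl2, 0 °C → rt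
Reagents that add atoms: none
Why: Steglich esterification gives the phosphonate that brings in C14 and C15 as a fluoride-labile ester, orthogonal to the later cinnamate.

Step 18
Reactants: 20 methyl ketone; 23 phosphonate
Product: 24 2-(trimethylsilyl)ethyl (E)-3-methyl-2-enoate (C13=C14)
Conditions: 23, NaH, THF, 0 °C; then 20, rt → 50 °C
Reagents that add atoms: none
Why: Horner–Wadsworth–Emmons olefination of the unhindered methyl ketone should favour the (E)-enoate with the larger chain trans to the ester. The minor (Z)-isomer is removed by chromatography because it would lead to the C13 epimer in step 19.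

Step 19
Reactants: 24 (E)-enoate
Product: 25 saturated (13S)-ester with C4 spiro-acetonide
Conditions: Cu(OAc)2·H2O (5 mol%), (R)-2,2'-bis(di-p-tolylphosphino)-1,1'-binaphthyl (5 mol%), (EtO)2MeSiH, t-BuOH, toluene, 0 °C → rt
Reagents that add atoms: none
Why: Enantioselective conjugate reduction of the β,β-disubstituted enoate by a chiral bisphosphine copper hydride. The ligand decides which face of C13 receives hydride, independently of the remote ring stereocentres. The alcohol protonates the copper enolate and turns the catalyst over.

Step 20
Reactants: 25 (13S)-ester acetonide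
Product: 26 C18,C19-diol
Conditions: PPTS, MeOH, rt
Reagents that add atoms: none
Why: Acid-catalysed transketalisation to methanol removes the acetonide; the silylethyl ester and the methylene should tolerate the mild acid.

Step 21
Reactants: 27 p-coumaric acid
Product: 29 (E)-3-[4-(tert-butyldimethylsilyloxy)phenyl]prop-2-enoic acid, via bis-silylated coumarate 28 (not isolated)
Conditions: TBSCl, imidazole, DMF, rt; then AcOH, THF, H2O, rt
Reagents that add atoms: tert-butyldimethylsilyl chloride, CC(C)(C)[Si](C)(C)Cl
Why: Exhaustive silylation followed by selective hydrolysis of the much more labile silyl ester leaves the phenol protected and the acid free.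

Step 22
Reactants: 26 diol; 29 protected coumaric acid
Product: 30 C18 (equatorial) coumarate with free axial C19 hydroxymethyl, (4S)
Conditions: DCC, DMAP (cat.), CH2Cl2, −20 °C, 29 added slowly (1.0 equiv)
Reagents that add atoms: none
Why: Steglich esterification; the equatorial hydroxymethyl should be acylated first because the axial one is screened by the syn-axial C10 methyl. This step makes C4 a stereocentre, with the rigid trans-decalin providing the discrimination (substrate control).

Step 23
Reactants: 30 monoester alcohol
Product: 31 axial C19 aldehyde
Conditions: DMP, NaHCO3, CH2Cl2, rt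
Reagents that add atoms: none
Why: Dess–Martin oxidation of the remaining neopentyl alcohol to a non-enolisable aldehyde.

Step 24
Reactants: 31 C19 aldehyde
Product: 33 doubly protected target (axial C19 methyl, silyl ether on the phenol, 2-(trimethylsilyl)ethyl ester at C15), via C19 tosylhydrazone 32 (not isolated)
Conditions: TsNHNH2, THF/EtOH, rt; then catecholborane, CHCl3, 0 °C; then NaOAc·3H2O, 60 °C
Reagents that add atoms: none
Why: Tosylhydrazone formation, hydride addition to C=N by catecholborane, and acetate-induced loss of sulfinate and N2 turn CHO into CH3 (mild variant of the Caglioti reduction). The cinnamate, the silyl groups and both alkenes should be untouched.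

Step 25
Reactants: 33 doubly protected target
Product: 34 target acid, (4S,5S,9R,10S,13S)
Conditions: Bu4NF, THF, 0 °C → rt; aq. NH4Cl
Reagents that add atoms: none
Why: Fluoride cleaves the aryl silyl ether and, by β-elimination of ethene and Me3SiF, the 2-(trimethylsilyl)ethyl ester in one operation. The hindered neopentyl cinnamate should survive, the more so once the phenoxide is formed.

## Compound list

1 | ethyl 2-oxocyclohexane-1-carboxylate | CCOC(=O)C1CCCCC1=O | starting material
2 | ethyl 1-(hydroxymethyl)-2-oxocyclohexane-1-carboxylate (racemic) | CCOC(=O)C1(CO)CCCCC1=O | intermediate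
3 | 2,2-bis(hydroxymethyl)cyclohexan-1-ol (racemic) | OCC1(CO)CCCCC1O | intermediate
4 | 3,3-dimethyl-2,4-dioxaspiro[5.5]undecan-7-ol (racemic) | CC1(C)OCC2(CO1)CCCCC2O | intermediate
5 | 3,3-dimethyl-2,4-dioxaspiro[5.5]undecan-7-one | CC1(C)OCC2(CO1)CCCCC2=O | intermediate
6 | 3,3,8-trimethyl-2,4-dioxaspiro[5.5]undecan-7-one (racemic) | CC1CCCC2(COC(C)(C)OC2)C1=O | intermediate
7 | 3,3,8-trimethyl-2,4-dioxaspiro[5.5]undec-7-en-7-yl trifluoromethanesulfonate | CC1=C(OS(=O)(=O)C(F)(F)F)C2(COC(C)(C)OC2)CCC1 | intermediate
8 | 7-(1-ethoxyethenyl)-3,3,8-trimethyl-2,4-dioxaspiro[5.5]undec-7-ene | CCOC(=C)C1=C(C)CCCC12COC(C)(C)OC2 | intermediate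
9 | 1-(3,3,8-trimethyl-2,4-dioxaspiro[5.5]undec-7-en-7-yl)ethan-1-one | CC(=O)C1=C(C)CCCC12COC(C)(C)OC2 | intermediate
10 | tert-butyldimethyl{[1-(3,3,8-trimethyl-2,4-dioxaspiro[5.5]undec-7-en-7-yl)ethenyl]oxy}silane (achiral diene) | C=C(O[Si](C)(C)C(C)(C)C)C1=C(C)CCCC12COC(C)(C)OC2 | intermediate
11 | ethyl buta-2,3-dienoate | C=C=CC(=O)OCC | starting material
12 | Diels–Alder adduct, (9R,10S): C5=C6 silyl enol ether, C8 methylene, C9 ethyl ester cis to C10 methyl, C4 spiro-acetonide | C=C1CC(O[Si](C)(C)C(C)(C)C)=C2C3(COC(C)(C)OC3)CCC[C@@]2(C)[C@@H]1C(=O)OCC | intermediate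
13 | trans-fused C6 ketone (H5 trans to C10 methyl), C9 ethyl ester | C=C1CC(=O)[C@@H]2C3(COC(C)(C)OC3)CCC[C@@]2(C)[C@@H]1C(=O)OCC | intermediate
14 | C6 axial alcohol (OH cis to C10 methyl), C9 ethyl ester | C=C1C[C@H](O)[C@@H]2C3(COC(C)(C)OC3)CCC[C@@]2(C)[C@@H]1C(=O)OCC | intermediate
15 | C6 O-alkyl S-methyl dithiocarbonate of 14 | C=C1C[C@H](OC(=S)SC)[C@@H]2C3(COC(C)(C)OC3)CCC[C@@]2(C)[C@@H]1C(=O)OCC | intermediate
16 | C6-deoxy ethyl ester (trans-decalin, C8 methylene, equatorial C9 ester, C4 spiro-acetonide) | C=C1CC[C@@H]2C3(COC(C)(C)OC3)CCC[C@@]2(C)[C@@H]1C(=O)OCC | intermediate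
17 | C11 primary alcohol | C=C1CC[C@@H]2C3(COC(C)(C)OC3)CCC[C@@]2(C)[C@@H]1CO | intermediate
18 | C11 aldehyde | C=C1CC[C@@H]2C3(COC(C)(C)OC3)CCC[C@@]2(C)[C@@H]1C=O | intermediate
19 | (E)-enone, C11=C12–C13(=O)CH3 | C=C1CC[C@@H]2C3(COC(C)(C)OC3)CCC[C@@]2(C)[C@@H]1/C=C/C(C)=O | intermediate
20 | saturated C13 methyl ketone | C=C1CC[C@@H]2C3(COC(C)(C)OC3)CCC[C@@]2(C)[C@@H]1CCC(C)=O | intermediate
21 | 2-(diethoxyphosphoryl)acetic acid | O=C(O)CP(=O)(OCC)OCC | starting material
22 | 2-(trimethylsilyl)ethanol | C[Si](C)(C)CCO | starting material
23 | 2-(trimethylsilyl)ethyl 2-(diethoxyphosphoryl)acetate | CCOP(=O)(OCC)CC(=O)OCC[Si](C)(C)C | intermediate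
24 | 2-(trimethylsilyl)ethyl (E)-3-methyl-2-enoate, C13=C14 | C=C1CC[C@@H]2C3(COC(C)(C)OC3)CCC[C@@]2(C)[C@@H]1CC/C(C)=C/C(=O)OCC[Si](C)(C)C | intermediate
25 | (13S)-2-(trimethylsilyl)ethyl ester with C4 spiro-acetonide | C=C1CC[C@@H]2C3(COC(C)(C)OC3)CCC[C@@]2(C)[C@@H]1CC[C@H](C)CC(=O)OCC[Si](C)(C)C | intermediate
26 | C18,C19-diol, (13S)-2-(trimethylsilyl)ethyl ester | C=C1CC[C@@H]2C(CO)(CO)CCC[C@@]2(C)[C@@H]1CC[C@H](C)CC(=O)OCC[Si](C)(C)C | intermediate
27 | p-coumaric acid, (E)-3-(4-hydroxyphenyl)prop-2-enoic acid | O=C(O)/C=C/c1ccc(O)cc1 | starting material
28 | tert-butyldimethylsilyl (E)-3-[4-(tert-butyldimethylsilyloxy)phenyl]prop-2-enoate | CC(C)(C)[Si](C)(C)OC(=O)/C=C/c1ccc(O[Si](C)(C)C(C)(C)C)cc1 | intermediate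
29 | (E)-3-[4-(tert-butyldimethylsilyloxy)phenyl]prop-2-enoic acid | O=C(O)/C=C/c1ccc(O[Si](C)(C)C(C)(C)C)cc1 | intermediate
30 | (4S)-C18 equatorial coumarate (phenol silyl ether), axial C19 hydroxymethyl | C=C1CC[C@@H]2[C@@](CO)(COC(=O)/C=C/c3ccc(O[Si](C)(C)C(C)(C)C)cc3)CCC[C@@]2(C)[C@@H]1CC[C@H](C)CC(=O)OCC[Si](C)(C)C | intermediate
31 | axial C19 aldehyde | C=C1CC[C@@H]2[C@@](C=O)(COC(=O)/C=C/c3ccc(O[Si](C)(C)C(C)(C)C)cc3)CCC[C@@]2(C)[C@@H]1CC[C@H](C)CC(=O)OCC[Si](C)(C)C | intermediate
32 | (E)-tosylhydrazone of the C19 aldehyde | C=C1CC[C@@H]2[C@@](/C=N/NS(=O)(=O)c3ccc(C)cc3)(COC(=O)/C=C/c3ccc(O[Si](C)(C)C(C)(C)C)cc3)CCC[C@@]2(C)[C@@H]1CC[C@H](C)CC(=O)OCC[Si](C)(C)C | intermediate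
33 | doubly protected target (axial C19 methyl, phenol silyl ether, C15 2-(trimethylsilyl)ethyl ester) | C=C1CC[C@@H]2[C@@](C)(COC(=O)/C=C/c3ccc(O[Si](C)(C)C(C)(C)C)cc3)CCC[C@@]2(C)[C@@H]1CC[C@H](C)CC(=O)OCC[Si](C)(C)C | intermediate
34 | target, (4S,5S,9R,10S,13S)-C18 (E)-p-coumarate of the 8(17)-en-15-oic acid | C=C1CC[C@@H]2[C@@](C)(COC(=O)/C=C/c3ccc(O)cc3)CCC[C@@]2(C)[C@@H]1CC[C@H](C)CC(=O)O | target

## Step count and least certain steps

Total: 25 steps. Longest linear sequence: 23 steps (1–16, 18–20, 22–25). Steps 17 and 21 prepare the two side reagents.

**Step 9 (key step, proposed new method).**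
- What may go wrong: the tetrasubstituted, twisted diene may react too slowly at the low temperature the catalyst needs. Protodesilylation of the enol ether by the strong acid, or a stepwise Mukaiyama–Michael course ending in an open-chain adduct or a cyclobutane, could then take over. Face selectivity and exo orientation are untested on an allenoate and on a diene this hindered.
- Fallback (from 10 and 11, back at 12): the cycloaddition is run without a catalyst in toluene at 110 °C in a sealed tube, a known reaction type for 2-silyloxydienes and for 2,6,6-trisubstituted 1-vinylcyclohexenes with allenic esters. This gives 12 as the racemate together with its mirror image, the ent-adduct F1. The two are separated by preparative chromatography on a chiral stationary phase, and 12 re-enters at step 10. Half of the material is lost.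

**Step 10.**
- What may go wrong: the C8=C17 double bond may migrate into conjugation once the C6 ketone is free (β,γ to α,β), or C5 may be protonated from the wrong face. The axial alcohol that results is also very hindered, which burdens step 11.
- Fallback (from 12, back at 16): 12 is treated with TsNHNH2 and PPTS in ethanol. The enol ether is protonated at C5 and captured directly as the C6 tosylhydrazone F2 without a basic medium. Reduction with catecholborane and then NaOAc·3H2O gives 16, bypassing 13, 14 and 15.

**Step 15.**
- What may go wrong: olefination of the hindered α-branched aldehyde may be slow, and on long heating C9 may epimerise or the methylene may move into conjugation with the aldehyde.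
- Fallback (from 18, back at 19): the lithium enolate of acetone (LiN(iPr)2, THF, −78 °C) adds to 18 within minutes to give the β-hydroxy ketone F3 as a mixture of C11 epimers. Mesylation with triethylamine brings about β-elimination to the (E)-enone 19.

**Step 22.**
- What may go wrong: discrimination between the two neopentyl hydroxymethyl groups may be insufficient, giving bis-acylation, the axial ester, or acyl migration between the 1,3-related oxygens.
- Fallback (from 26, back at 33): the bulkier triisopropylsilyl chloride (imidazole, CH2Cl2, 0 °C) is used to mark the equatorial oxygen, giving the silyl ether F4. The axial alcohol is converted with PPh3, I2 and imidazole in hot toluene to the iodide F5, which is reduced with Bu3SnH and AIBN to the C19 methyl compound F6. No cinnamate is present at that stage. HF·pyridine frees the equatorial alcohol F7, which is esterified with 29 (DCC, DMAP) to give 33.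

**Step 24.**
- What may go wrong: hydride delivery to the hindered neopentyl tosylhydrazone may be slow, and prolonged exposure to catecholborane may cause conjugate reduction of the cinnamate or loss of the aryl silyl ether.
- Fallback (from 30, back at 33): the axial alcohol of 30 is converted with MsCl and Et3N to the mesylate F8. F8 is reduced with NaI and Zn in refluxing 1,2-dimethoxyethane (iodide displacement, then zinc insertion and protonation) to 33. Steps 23 and 24 are not needed.

## Further compounds

F1 | step 9 | mirror image of adduct 12, (9S,10R) | C=C1CC(O[Si](C)(C)C(C)(C)C)=C2C3(COC(C)(C)OC3)CCC[C@]2(C)[C@H]1C(=O)OCC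
F2 | step 10 | C6 tosylhydrazone of the trans-fused ketone, C9 ethyl ester | C=C1C/C(=N\NS(=O)(=O)c2ccc(C)cc2)[C@@H]2C3(COC(C)(C)OC3)CCC[C@@]2(C)[C@@H]1C(=O)OCC
F3 | step 15 | β-hydroxy ketone from aldol addition of acetone to 18 (both C11 epimers) | C=C1CC[C@@H]2C3(COC(C)(C)OC3)CCC[C@@]2(C)[C@@H]1C(O)CC(C)=O
F4 | step 22 | equatorial C18 triisopropylsilyl ether, axial C19 hydroxymethyl | C=C1CC[C@@H]2[C@@](CO)(CO[Si](C(C)C)(C(C)C)C(C)C)CCC[C@@]2(C)[C@@H]1CC[C@H](C)CC(=O)OCC[Si](C)(C)C
F5 | step 22 | axial C19 iodide, C18 triisopropylsilyl ether | C=C1CC[C@@H]2[C@@](CI)(CO[Si](C(C)C)(C(C)C)C(C)C)CCC[C@@]2(C)[C@@H]1CC[C@H](C)CC(=O)OCC[Si](C)(C)C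
F6 | step 22 | axial C19 methyl, C18 triisopropylsilyl ether | C=C1CC[C@@H]2[C@@](C)(CO[Si](C(C)C)(C(C)C)C(C)C)CCC[C@@]2(C)[C@@H]1CC[C@H](C)CC(=O)OCC[Si](C)(C)C
F7 | step 22 | axial C19 methyl, free equatorial C18 alcohol | C=C1CC[C@@H]2[C@@](C)(CO)CCC[C@@]2(C)[C@@H]1CC[C@H](C)CC(=O)OCC[Si](C)(C)C
F8 | step 24 | axial C19 methanesulfonate of 30 | C=C1CC[C@@H]2[C@@](COS(C)(=O)=O)(COC(=O)/C=C/c3ccc(O[Si](C)(C)C(C)(C)C)cc3)CCC[C@@]2(C)[C@@H]1CC[C@H](C)CC(=O)OCC[Si](C)(C)C
A1 | alternative 1 | trans-fused bicyclic C18 aldehyde with C1=C2 alkene and C8 dioxolane | O1CCOC12CC[C@@H]3[C@@](C)(C=O)CC=C[C@@]3(C)[C@@H]2CC[C@H](C)CCO[Si](c1ccccc1)(c1ccccc1)C(C)(C)C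
A2 | alternative 1 | acyclic trienal: (E)-2-methyl-2-enal C4=C5, diene C10=C1–C2=C3, C8 dioxolane, preset C9 and C13 | C=C/C=C(\C)[C@H](CC[C@H](C)CCO[Si](c1ccccc1)(c1ccccc1)C(C)(C)C)C1(CC/C=C(\C)C=O)OCCO1
A3 | alternative 2 | ring B allylic triethylsilyl ether with exocyclic C9=C11 alkene (C8 drawn as one epimer) | CC[Si](CC)(CC)O[C@@H]1CC[C@@H]2[C@@](C)(COCc3ccc(OC)cc3)CCC[C@@]2(C)/C1=C\C[C@H](C)CCO[Si](c1ccccc1)(c1ccccc1)C(C)(C)C
A4 | alternative 2 | ring A ynal: C5 3-oxopropyl chain, C10 alkyne C9≡C11 carrying C12–C15, C4 with axial methyl and equatorial p-methoxybenzyloxymethyl | O=CCC[C@@H]1[C@@](C)(COCc2ccc(OC)cc2)CCC[C@@]1(C)C#CC[C@H](C)CCO[Si](c1ccccc1)(c1ccccc1)C(C)(C)C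
A5 | alternative 2 | dehydroabietic acid | CC(C)C1=CC2=C(C=C1)[C@]3(CCC[C@@]([C@@H]3CC2)(C)C(=O)O)C
A6 | alternative 3 | trans-fused cycloadduct with C8 silyl ether, C6=C7 alkene and C11 methyl ester | CC(C)(C)[Si](C)(C)O[C@@H]1C=C[C@@H]2[C@@](C)(CO[Si](c3ccccc3)(c3ccccc3)C(C)(C)C)CCC[C@@]2(C)[C@@H]1C(=O)OC
A7 | alternative 3 | acyclic triene: (E,E)-1-silyloxydiene C5–C8, quaternary C4, (E)-3-methyl-2-enoate C9=C10 | CC(C)(C)[Si](C)(C)O/C=C/C=C/[C@@](C)(CO[Si](c1ccccc1)(c1ccccc1)C(C)(C)C)CCC/C(C)=C/C(=O)OC
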